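**Plan**

- Retrosynthesis: the benzylic ester C–O bond is cut first, giving (S)-1-(3,4,5-trimethoxyphenyl)propan-1-ol and a Z-configured 2-(angeloyloxymethyl)but-2-enoic acid. The acid is cut at its allylic ester C–O bond and at the C2–carboxyl bond, back to (Z)-2-iodobut-2-en-1-ol, angelic acid and CO.
- Enabling feature: the benzene ring carries three neighbouring oxygens on C3, C4 and C5 and the side chain on C1 across the ring, so it is symmetric about the C1–C4 axis. It is cut at C2–C3 and C5–C6 into 1,3-dimethoxyacetone (C3 to C5) and a 2-substituted malondialdehyde unit (C2, C1, C6) that already carries the carbinol.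
- Forward: the chiral three-carbon enaminal is made from methyl 3-oxopentanoate. The arene, the only ring, is then closed by [3+3] condensation with dimethoxyacetone, the phenol is methylated and the carbinol is unmasked. The acid is built separately from crotonaldehyde and joined in the last step.
- Stereochemistry: the (S)-carbinol comes from a Noyori hydrogenation with (S)-BINAP and its C–O bond is never broken. The Z-alkene of the hydroxymethylbutenoate comes from the (Z)-α-iodoenal by carbonylation with retention. The angelate Z-alkene is bought with angelic acid.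

Key step: step 6

Remark: enaminal 5 is drawn with the dimethylamino group trans to the formyl group; this push-pull double bond isomerises readily and its geometry is not carried into the product.

**Route**

Step 1
Reactants: 1 methyl 3-oxopentanoate
Product: 2 methyl (S)-3-hydroxypentanoate
Conditions: RuCl2[(S)-BINAP] (0.1 mol %), H2 (50 atm), MeOH, 50 °C
Reagents that add atoms: none
Why: Noyori asymmetric hydrogenation of a β-keto ester, in which the keto and ester oxygens chelate ruthenium and the (S)-BINAP ligand directs hydride to the face that gives the (S)-carbinol, the only stereocentre of the aryl fragment.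

Step 2
Reactants: 2 methyl (S)-3-hydroxypentanoate
Product: 3 methyl (S)-3-(tert-butyldimethylsilyloxy)pentanoate
Conditions: TBSCl, imidazole, DMF, rt
Reagents that add atoms: tert-butyldimethylsilyl chloride, CC(C)(C)[Si](C)(C)Cl
Why: Corey silylation of a secondary alcohol; the silyl ether should withstand hydride, alkoxide and carbonate and is later removed by fluoride without touching the C–O bond of the stereocentre.

Step 3
Reactants: 3 methyl (S)-3-(tert-butyldimethylsilyloxy)pentanoate
Product: 4 (S)-3-(tert-butyldimethylsilyloxy)pentanal
Conditions: i-Bu2AlH (1.1 equiv), CH2Cl2, −78 °C; then MeOH, aq. potassium sodium tartrate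
Reagents that add atoms: none
Why: Partial ester reduction with i-Bu2AlH, reliable for β-silyloxy esters because the tetrahedral aluminium hemiacetal persists at −78 °C and releases the aldehyde only on quench; the stereocentre is not involved.

Step 4
Reactants: 4 (S)-3-(tert-butyldimethylsilyloxy)pentanal
Product: 5 (S,E)-2-[1-(tert-butyldimethylsilyloxy)propyl]-3-(dimethylamino)acrylaldehyde
Conditions: Me2NCH(OMe)2 (2 equiv), toluene, 60 °C
Reagents that add atoms: N,N-dimethylformamide dimethyl acetal, COC(OC)N(C)C
Why: Aminomethylenation of an enolisable aldehyde with a formamide acetal: methoxide released from the reagent enolises the aldehyde, the enolate adds to the methoxymethyleneiminium ion and loss of methanol gives the push-pull enaminal, the moderate temperature being chosen to keep β-elimination of silanol slow.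

Step 5
Reactants: 6 1,3-dimethoxypropan-2-ol
Product: 7 1,3-dimethoxypropan-2-one
Conditions: (COCl)2, DMSO, CH2Cl2, −78 °C; Et3N, −78 °C → rt; filtration, distillation
Reagents that add atoms: none
Why: Swern oxidation of a secondary alcohol, with a non-aqueous work-up that suits the small water-soluble ketone.

Step 6
Reactants: 5 (S,E)-2-[1-(tert-butyldimethylsilyloxy)propyl]-3-(dimethylamino)acrylaldehyde; 7 1,3-dimethoxypropan-2-one (1.3 equiv)
Product: 9 (S)-4-[1-(tert-butyldimethylsilyloxy)propyl]-2,6-dimethoxyphenol, via open-chain keto enal 8 (not isolated)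
Conditions: KOt-Bu (2.5 equiv), t-BuOH/THF, 0 → 50 °C; then AcOH, 0 °C
Reagents that add atoms: none
Why: The potassium enolate of 7 attacks the aminomethylene carbon of the vinylogous formamide 5 and dimethylamine is expelled, giving keto enal 8, whose alkene geometry equilibrates through its dienolate; the second α-methoxy enolate then closes the ring by a 6-(enolendo)-exo-trig aldol addition onto the aldehyde, and loss of water followed by enolisation of the 6-methoxycyclohexa-2,4-dienone gives the phenoxide (initial aldol at the formyl group followed by closure at the aminomethylene carbon would give the same phenol). The closest known reaction type is the base-mediated [3+3] phenol synthesis from ketones with two α-methylene groups and 2-substituted malondialdehyde equivalents such as aminoacroleins, vinamidinium salts or sodium nitromalonaldehyde. No new stereocentre is formed; the (S)-carbinol set in step 1 only becomes benzylic. Regioselectivity is not in question because both three-carbon partners are symmetric about the C1–C4 axis of the new ring, so either pairing of their termini gives the same arene with oxygen on C3, C4 and C5 and hydrogen on C2 and C6. The selectivity the step does need is loss of dimethylamine and water and not of silanolate: the carbinol carbon has no acidic hydrogen, the silyloxide is a poor leaving group, and the moderate temperature with a cold acetic acid quench should keep the phenoxide from expelling silanolate to a para-quinone methide.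

Step 7
Reactants: 9 (S)-4-[1-(tert-butyldimethylsilyloxy)propyl]-2,6-dimethoxyphenol
Product: 10 (S)-tert-butyldimethyl[1-(3,4,5-trimethoxyphenyl)propoxy]silane
Conditions: MeI, K2CO3, DMF, rt (crude 9 used directly)
Reagents that add atoms: iodomethane, CI
Why: Williamson methylation of the phenoxide under mild carbonate conditions, which turns the quinone-methide-prone 4-hydroxybenzyl ether into the robust 3,4,5-trimethoxyaryl system.

Step 8
Reactants: 10 (S)-tert-butyldimethyl[1-(3,4,5-trimethoxyphenyl)propoxy]silane
Product: 11 (S)-1-(3,4,5-trimethoxyphenyl)propan-1-ol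
Conditions: Bu4NF, THF, rt
Reagents that add atoms: none
Why: Fluoride cleavage of the silyl ether occurs at silicon, so the benzylic C–O bond and the S configuration remain intact.

Step 9
Reactants: 12 crotonaldehyde ((E)-but-2-enal)
Product: 13 (Z)-2-iodobut-2-enal
Conditions: I2, K2CO3, 4-(dimethylamino)pyridine (0.2 equiv), THF/H2O, rt
Reagents that add atoms: iodine, II
Why: Amine-mediated α-iodination of an enal (Morita–Baylis–Hillman-type addition of the pyridine, iodination of the enolate, loss of the pyridine), a standard preparation that should give the isomer with methyl trans to the formyl group, i.e. Z.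

Step 10
Reactants: 13 (Z)-2-iodobut-2-enal
Product: 14 (Z)-2-iodobut-2-en-1-ol
Conditions: NaBH4, MeOH, 0 °C
Reagents that add atoms: none
Why: 1,2-Reduction of the enal by borohydride, which leaves the alkene geometry and the C–I bond untouched.

Step 11
Reactants: 14 (Z)-2-iodobut-2-en-1-ol
Product: 15 2-(trimethylsilyl)ethyl (Z)-2-(hydroxymethyl)but-2-enoate
Conditions: CO (1 atm), PdCl2(PPh3)2 (5 mol %), Me3SiCH2CH2OH (10 equiv), Et3N, DMF, 60 °C
Reagents that add atoms: carbon monoxide, [C-]#[O+]; 2-(trimethylsilyl)ethanol, C[Si](C)(C)CCO
Why: Palladium-catalysed alkoxycarbonylation of an alkenyl iodide (Heck carbonylation): oxidative addition of zerovalent palladium to the C–I bond and CO insertion proceed with retention, so the carboxyl takes the place of iodine cis to the methyl group (Z), and the large excess of the silylethanol should outcompete the substrate hydroxyl in the alcoholysis of the acylpalladium species.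

Step 12
Reactants: 15 2-(trimethylsilyl)ethyl (Z)-2-(hydroxymethyl)but-2-enoate; 16 angelic acid ((Z)-2-methylbut-2-enoic acid)
Product: 18 2-(trimethylsilyl)ethyl (Z)-2-{[(Z)-2-methylbut-2-enoyl]oxymethyl}but-2-enoate, via angelic 2,4,6-trichlorobenzoic anhydride 17 (not isolated)
Conditions: 16, 2,4,6-Cl3C6H2COCl, Et3N, toluene, rt; then 15, 75 °C
Reagents that add atoms: none
Why: Yamaguchi-type mixed-anhydride acylation run without a nucleophilic catalyst: the primary allylic alcohol attacks the angeloyl carbonyl because the aroyl carbonyl is shielded by two ortho chlorines, and leaving out the pyridine catalyst avoids the conjugate-addition pathway that turns angelates into tiglates.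

Step 13
Reactants: 18 2-(trimethylsilyl)ethyl (Z)-2-{[(Z)-2-methylbut-2-enoyl]oxymethyl}but-2-enoate
Product: 19 (Z)-2-{[(Z)-2-methylbut-2-enoyl]oxymethyl}but-2-enoic acid
Conditions: Bu4NF, THF, 0 °C → rt; then 1 M HCl
Reagents that add atoms: none
Why: Fluoride-induced fragmentation of the 2-(trimethylsilyl)ethyl ester (β-elimination to ethylene and Me3SiF) frees the acid under conditions that should leave the angelate ester and both Z-alkenes alone.

Step 14
Reactants: 11 (S)-1-(3,4,5-trimethoxyphenyl)propan-1-ol; 19 (Z)-2-{[(Z)-2-methylbut-2-enoyl]oxymethyl}but-2-enoic acid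
Product: 21 (S)-1-(3,4,5-trimethoxyphenyl)propyl (Z)-2-{[(Z)-2-methylbut-2-enoyl]oxymethyl}but-2-enoate (CNP0198521.1), via acyl 2,4,6-trichlorobenzoic anhydride 20 (not isolated)
Conditions: 19, 2,4,6-Cl3C6H2COCl, Et3N, toluene, rt; then 11, 75 °C
Reagents that add atoms: none
Why: Yamaguchi-type esterification through the mixed anhydride, again without a nucleophilic catalyst: acylation takes place at the carbinol oxygen, so the C–O bond of the stereocentre is not broken and the S configuration is retained, while the catalyst-free conditions protect the two Z-alkenes and the allylic acyloxy group from conjugate addition.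

**Compound list**

1 | methyl 3-oxopentanoate | CCC(=O)CC(=O)OC | starting material
2 | methyl (S)-3-hydroxypentanoate | CC[C@H](O)CC(=O)OC | intermediate
3 | methyl (S)-3-(tert-butyldimethylsilyloxy)pentanoate | CC(C)(C)[Si](C)(C)O[C@@H](CC)CC(=O)OC | intermediate
4 | (S)-3-(tert-butyldimethylsilyloxy)pentanal | CC(C)(C)[Si](C)(C)O[C@@H](CC)CC=O | intermediate
5 | (S,E)-2-[1-(tert-butyldimethylsilyloxy)propyl]-3-(dimethylamino)acrylaldehyde (amino group trans to formyl, geometry labile) | CC(C)(C)[Si](C)(C)O[C@@H](CC)/C(C=O)=C\N(C)C | intermediate
6 | 1,3-dimethoxypropan-2-ol | COCC(O)COC | starting material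
7 | 1,3-dimethoxypropan-2-one | COCC(=O)COC | intermediate
8 | 2-[(S)-1-(tert-butyldimethylsilyloxy)propyl]-4,6-dimethoxy-5-oxohex-2-enal (open-chain keto enal; mixture at C4 and about the alkene) | CC(C)(C)[Si](C)(C)O[C@@H](CC)C(C=O)=CC(OC)C(=O)COC | intermediate (not isolated)
9 | (S)-4-[1-(tert-butyldimethylsilyloxy)propyl]-2,6-dimethoxyphenol | CC(C)(C)[Si](C)(C)O[C@@H](CC)c1cc(OC)c(O)c(OC)c1 | intermediate
10 | (S)-tert-butyldimethyl[1-(3,4,5-trimethoxyphenyl)propoxy]silane | CC(C)(C)[Si](C)(C)O[C@@H](CC)c1cc(OC)c(OC)c(OC)c1 | intermediate
11 | (S)-1-(3,4,5-trimethoxyphenyl)propan-1-ol | O[C@@H](CC)c1cc(OC)c(OC)c(OC)c1 | intermediate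
12 | crotonaldehyde ((E)-but-2-enal) | C/C=C/C=O | starting material
13 | (Z)-2-iodobut-2-enal | C/C=C(\I)C=O | intermediate
14 | (Z)-2-iodobut-2-en-1-ol | C/C=C(\I)CO | intermediate
15 | 2-(trimethylsilyl)ethyl (Z)-2-(hydroxymethyl)but-2-enoate | C/C=C(/CO)C(=O)OCC[Si](C)(C)C | intermediate
16 | angelic acid ((Z)-2-methylbut-2-enoic acid) | C/C=C(/C)C(=O)O | starting material
17 | angelic 2,4,6-trichlorobenzoic anhydride | C/C=C(/C)C(=O)OC(=O)c1c(Cl)cc(Cl)cc1Cl | intermediate (not isolated)
18 | 2-(trimethylsilyl)ethyl (Z)-2-{[(Z)-2-methylbut-2-enoyl]oxymethyl}but-2-enoate | C/C=C(/C)C(=O)OC/C(=C/C)C(=O)OCC[Si](C)(C)C | intermediate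
19 | (Z)-2-{[(Z)-2-methylbut-2-enoyl]oxymethyl}but-2-enoic acid | C/C=C(/C)C(=O)OC/C(=C/C)C(=O)O | intermediate
20 | (Z)-2-{[(Z)-2-methylbut-2-enoyl]oxymethyl}but-2-enoic 2,4,6-trichlorobenzoic anhydride | C/C=C(/C)C(=O)OC/C(=C/C)C(=O)OC(=O)c1c(Cl)cc(Cl)cc1Cl | intermediate (not isolated)
21 | (S)-1-(3,4,5-trimethoxyphenyl)propyl (Z)-2-{[(Z)-2-methylbut-2-enoyl]oxymethyl}but-2-enoate (CNP0198521.1) | C/C=C(/C)C(=O)OC/C(=C/C)C(=O)O[C@@H](CC)c1cc(OC)c(OC)c(OC)c1 | target

**Step count**

Total: 14 steps. Longest linear sequence: 8 steps (steps 1, 2, 3, 4, 6, 7, 8 and 14). The acid branch (steps 9 to 13) and the ketone (step 5) are convergent.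

**Steps most likely to fail**

1. Step 6 (ring construction). The enolate of 7 may add too slowly to the weakly electrophilic vinylogous formamide, so that self-condensation of the ketone, or β-elimination of silanolate from the open-chain aldehyde enolate, overtakes ring closure. The fallback sets out from 5 and raises the electrophilicity of the three-carbon unit. Condensation of 5 with dimethylammonium tetrafluoroborate (EtOH, rt) should give the symmetric vinamidinium salt (S)-N-{2-[1-(tert-butyldimethylsilyloxy)propyl]-3-(dimethylamino)prop-2-en-1-ylidene}-N-methylmethanaminium tetrafluoroborate F1, a cationic bis-electrophile of the kind used in enolate annulations. With the potassium enolate of 7 (KOt-Bu, THF, 0 → 45 °C) it should lose both dimethylamino groups without passing through an aldehyde enolate, and it comes back to the route at phenol 9.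

2. Step 4 (aminomethylenation). Under the basic condensation the aldehyde enolate may expel silanol (E1cB) or undergo aldol self-condensation faster than it is aminomethylenated. The fallback sets out from 4 and separates enolisation from C–C bond formation. Soft enolisation (Me3SiOTf, Et3N, CH2Cl2, 0 °C) should give the enol silane (S)-tert-butyldimethyl{[1-(trimethylsilyloxy)pent-1-en-3-yl]oxy}silane F2 without a free enolate. Vilsmeier formylation of this enol ether with (chloromethylene)dimethyliminium chloride (CH2Cl2, 0 °C, then aq. K2CO3), the classical entry to 2-substituted 3-(dimethylamino)acroleins, comes back to the route at enaminal 5.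

3. Step 14 (final esterification). Acylation of the hindered secondary benzylic alcohol may be slow, and forcing it with heat or a nucleophilic catalyst invites conjugate displacement of the allylic angelate and Z-to-E isomerisation in the activated acid. The fallback forms the benzylic ester with an acid that has no allylic leaving group and introduces the angelate last.
 - Setting out from 14, silylation (TBSCl, imidazole, DMF) gives (Z)-tert-butyl[(2-iodobut-2-en-1-yl)oxy]dimethylsilane F3.
 - Palladium-catalysed hydroxycarbonylation (Pd(OAc)2, PPh3, CO, KOAc, DMF/H2O, 50 °C) gives (Z)-2-[(tert-butyldimethylsilyloxy)methyl]but-2-enoic acid F4.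
 - Its 2,4,6-trichlorobenzoic mixed anhydride acylates 11 (toluene, with 4-(dimethylamino)pyridine at rt now tolerable) to give (S)-1-(3,4,5-trimethoxyphenyl)propyl (Z)-2-[(tert-butyldimethylsilyloxy)methyl]but-2-enoate F5.
 - HF·pyridine (THF, 0 °C) gives (S)-1-(3,4,5-trimethoxyphenyl)propyl (Z)-2-(hydroxymethyl)but-2-enoate F6.
 - Acylation of its primary hydroxyl with anhydride 17 as in step 12 comes back to the route at target 21.

**Further compounds**

F1 | step 6 | (S)-N-{2-[1-(tert-butyldimethylsilyloxy)propyl]-3-(dimethylamino)prop-2-en-1-ylidene}-N-methylmethanaminium tetrafluoroborate | CC(C)(C)[Si](C)(C)O[C@@H](CC)C(C=[N+](C)C)=CN(C)C.F[B-](F)(F)F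
F2 | step 4 | (S)-tert-butyldimethyl{[1-(trimethylsilyloxy)pent-1-en-3-yl]oxy}silane | CC(C)(C)[Si](C)(C)O[C@@H](CC)C=CO[Si](C)(C)C
F3 | step 14 | (Z)-tert-butyl[(2-iodobut-2-en-1-yl)oxy]dimethylsilane | C/C=C(\I)CO[Si](C)(C)C(C)(C)C
F4 | step 14 | (Z)-2-[(tert-butyldimethylsilyloxy)methyl]but-2-enoic acid | C/C=C(/CO[Si](C)(C)C(C)(C)C)C(=O)O
F5 | step 14 | (S)-1-(3,4,5-trimethoxyphenyl)propyl (Z)-2-[(tert-butyldimethylsilyloxy)methyl]but-2-enoate | C/C=C(/CO[Si](C)(C)C(C)(C)C)C(=O)O[C@@H](CC)c1cc(OC)c(OC)c(OC)c1
F6 | step 14 | (S)-1-(3,4,5-trimethoxyphenyl)propyl (Z)-2-(hydroxymethyl)but-2-enoate | C/C=C(/CO)C(=O)O[C@@H](CC)c1cc(OC)c(OC)c(OC)c1
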